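Start from the constants of step 3, because the question is a share inside the pair that step connects.

    starting material + partner + by-product → target + 2 by-product (k1 = 5.67 M⁻² h⁻¹)
    starting material + partner → target + by-product (k2 = 0.0527 M⁻¹ h⁻¹)
    target ⇌ isomer of the product (K3 = 0.32, k3 = 0.0237 h⁻¹)
    2 partner → homo dimer (k4 = 0.335 M⁻¹ h⁻¹)
    partner + protic impurity → quenched reagent (k5 = 2.01 M⁻¹ h⁻¹)

| setting | larch | oak | cedar | ash |
|---|---|---|---|---|
| starting material | 0.14 M | 0.14 M | 0.14 M | 0.14 M (fed, over 20 h) |
| partner | 0.280 M (in portions, 2, over 20 h) | 0.280 M | 0.280 M (fed, over 20 h) | 0.280 M |
| protic impurity | 0.0140 M | 0.0140 M | 0.0140 M | 0.0140 M |
| time | 4.0 d | 4.0 d | 4.0 d | 4.0 d |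
| remark | first portion at the start, last at 20 h | everything together at the start | all else is in the flask from the start; the feed brings no volume worth counting | all else is in the flask from the start; the feed brings no volume worth counting |

* the flask that comes out highest in share of target in target plus isomer of the product, or "all alike" when all lie within 1.5 percentage points (larch / oak / cedar / ash / all alike)
* share of target in target plus isomer of the product at the end, larch
* share of target in target plus isomer of the product at the end, oak
* share of target in target plus isomer of the product at the end, cedar
* share of target in target plus isomer of the product at the end, ash

- two of one species on the left: rate k times its square, two consumed each time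
- run time (larch): 4.0 d

Write the resting share first: the target's share of target plus isomer at equilibrium of step 3, 75.8%. In cedar the relaxation half-life of 0.295 d is shorter than the run of 4.0 d, so expect cedar near that share.

Now object: product still forms late and enters as target, so the share trails above the resting share. Balance the share, taking the excess as steady. As an estimate, the excess then equals the relative growth rate of the pair times the lag time, the isomer's resting share divided by the relaxation rate, 2.48 h.

To get the growth rate, balance the reagent charged in the smaller amount, the starting material. Each turn of step 1 or 2 adds one to the pair and one net by-product, so in cedar c_pair = c_by-product = 0.14 M minus c_starting material. Guess cedar late with pair and starting material each at 0.0700 M, half of the charge. Partner then goes into product as a pseudo-first-order loss, a = k1·c_starting material·c_by-product + k2·c_starting material = 0.0315 h⁻¹, and the pair's relative growth rate is a·c_partner/c_pair.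

What is c_partner? Try dimerisation as the sole sink over the 76.0 h after the feed, with the partner at the end of the feed taken as large: 0.0196 M, giving an excess of 2.2 percentage points, a size that matters against the margin of 1.5 points. But that ignores a, which is faster than dimerisation at that level. Solve these two sinks together, with a held constant and the partner at the end of the feed again taken as large: the estimate is a·exp(−a·t)/(2·k4·(1−exp(−a·t))) = 0.004729 M. The excess falls to 0.53 points, so my reckoning for cedar is 76.3%. One doubt stays: the guess of the pair sits inside each term.

The forecast gives 76.3% for larch, 76.5% for oak, 76.2% for cedar and 76.9% for ash, hence all alike, since a late tail “leaves a small excess of target”.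

The run reads 76.3% in larch, 76.2% in oak, 76.3% in cedar and 76.8% in ash, so the answer is all alike, the ash–oak gap of 0.60 points being less than the margin. Watch the partner tail: the lag time on cedar's end state gives 0.34 points against a read excess of 0.50 points. Charge cedar with 0.48 M of partner instead: the end state of that neighbouring flask, with 21.5% starting material and 1.15% partner left, gives 76.0%, and that flask reads 76.1%.

(The rate constants belong to no real substance; the run is a simulation.)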